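## Retrosynthetic overview

1. δ-Lactone (formed last): C1–O2 bond by spontaneous lactonisation of a 6-alkyl-β-resorcylic acid carrying the free (R)-2'-hydroxyl.
2. Arene (formed first): C4a–C8a bond by intramolecular aldol condensation (C2 onto C7) of a linear 9-hydroxy-3,5,7-trioxo acid, unmasked from a 6-(2-oxoalkyl)-4-hydroxy-2-pyrone.
3. Chain assembly: acylation of the dianion of triacetic acid lactone with a (4R)-β-lactone, which delivers the C3 stereocentre and its free alkoxide in one operation.
4. β-Lactone from CO and a terminal (R)-epoxide; the epoxy alcohol from mono-opening of C2-symmetric (2R,8R)-1,2:8,9-diepoxynonane with BuMgBr (one resolution sets both stereocentres).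
5. Bis-epoxide from nona-1,8-diene by epoxidation and hydrolytic kinetic resolution.

Assumption: the SMILES is read as (3R)-6,8-dihydroxy-3-[(6S)-6-hydroxyundecyl]-3,4-dihydroisocoumarin; (R,R)-(salen)Co(OAc) means Co(C36H52N2O2)(OAc) with the (R,R)-N,N'-bis(3,5-di-tert-butylsalicylidene)cyclohexane-1,2-diamine dianion (trivalent cobalt), and [(salph)Al(THF)2][Co(CO)4] means [Al(C36H46N2O2)(THF)2][Co(CO)4] with the N,N'-bis(3,5-di-tert-butylsalicylidene)benzene-1,2-diamine dianion, both used as preformed catalysts.

## Route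

Step 1
Reactants: 1 nona-1,8-diene
Product: 2 1,2:8,9-diepoxynonane (2-[5-(oxiran-2-yl)pentyl]oxirane), statistical mixture of (R,R), (S,S) and meso isomers
Conditions: mCPBA (2.3 equiv), CH2Cl2, 0 °C → rt, 16 h; aq Na2SO3/NaHCO3 wash
Reagents that add atoms: mCPBA (3-chloroperoxybenzoic acid), O=C(OO)c1cccc(Cl)c1
Why: Prilezhaev epoxidation of two isolated terminal alkenes is reliable, and no selectivity is needed because both stereocentres are fixed in step 2.

Step 2
Reactants: 2 1,2:8,9-diepoxynonane (isomer mixture)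
Product: 3 (2R,8R)-1,2:8,9-diepoxynonane ((2R)-2-{5-[(2R)-oxiran-2-yl]pentyl}oxirane)
Conditions: (R,R)-(salen)Co(OAc) (2 mol %), H2O (1.1 equiv), THF (minimal), 0 °C → rt, 24 h; distillation or chromatography from the polar diols
Reagents that add atoms: none
Why: Jacobsen hydrolytic kinetic resolution, using the catalyst enantiomer that hydrolyses (S)-configured alkyloxirane termini and leaves (R) termini, converts the meso and (S,S) isomers to diols so that only the (R,R)-bis-epoxide survives (maximum 25 %, ee raised by the double selection), which fixes both stereocentres of the target at once.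

Step 3
Reactants: 3 (2R,8R)-1,2:8,9-diepoxynonane; 4 n-butylmagnesium bromide
Product: 5 (6S,12R)-12,13-epoxytridecan-6-ol ((6S)-1-[(2R)-oxiran-2-yl]undecan-6-ol)
Conditions: 4 (0.8 equiv, slow addition), CuI (10 mol %), THF, −40 °C; aq NH4Cl; unreacted 3 recovered and recycled
Reagents that add atoms: n-butylmagnesium bromide 4, CCCC[Mg]Br
Why: Copper-catalysed Grignard opening of a terminal epoxide occurs by SN2 attack at the CH2 terminus, so the carbinol carbon is untouched (its descriptor becomes S only through the priority change), and because 3 is C2-symmetric the two ends are identical and only the mono/bis ratio is statistical.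

Step 4
Reactants: 5 (6S,12R)-12,13-epoxytridecan-6-ol; 6 carbon monoxide
Product: 7 (4R)-4-[(6S)-6-hydroxyundecyl]oxetan-2-one
Conditions: [(salph)Al(THF)2][Co(CO)4] (2 mol %), CO (60 bar), DME, 50 °C, 12 h
Reagents that add atoms: carbon monoxide 6, [C-]#[O+]
Why: Ring-expanding epoxide carbonylation (Coates type) proceeds by Co(CO)4− attack at the CH2 terminus of the aluminium-activated epoxide, CO insertion and ring closure by the alkoxide, so the C–O bond at the stereocentre is never broken and the (R)-configuration is retained; a remote secondary hydroxyl has no favourable translactonisation pathway.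

Step 5
Reactants: 7 (4R)-4-[(6S)-6-hydroxyundecyl]oxetan-2-one; 8 4-hydroxy-6-methyl-2H-pyran-2-one (triacetic acid lactone)
Product: 12 (3R)-6,8-dihydroxy-3-[(6S)-6-hydroxyundecyl]-3,4-dihydro-1H-isochromen-1-one, via tetraketide pyrone 9 (not isolated), via linear trioxo acid 10 (not isolated), via resorcylic acid 11 (not isolated)
Conditions: 8 (3.2 equiv), LiN(iPr)2 (6.4 equiv), THF–DMPU, −78 → −30 °C, 1 h; 7 added at −78 °C, → −20 °C, 2 h; then 2 M aq KOH, rt, 16 h; then 6 M HCl to pH 1, rt → 40 °C, 2 h
Reagents that add atoms: potassium hydroxide (aqueous), [K+].[OH-] (its oxygen enters the carboxyl group when the pyrone opens; one carboxyl oxygen leaves again as water on lactonisation)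
Why: Proposed new method: the methyl carbanion of the triacetic acid lactone dianion (a hard lithium dienolate known to be acylated by esters at this carbon) should attack the strained acyl carbon of 7 with acyl C–O cleavage, as lithium ester enolates and lithiated phosphonates do with 4-alkyl-β-lactones (closest known reaction types: Claisen-type acylation of polyketide polyanions and hard-nucleophile β-lactone opening), giving 9 with the C3 stereocentre carried over untouched as a free alkoxide; aqueous KOH then opens the pyrone to the linear polyketide 10, whose C2 carbanion closes onto the C7 ketone (biomimetic intramolecular aldol condensation and aromatisation, known for 6-(2-oxoalkyl)-4-hydroxy-2-pyrones) to give 11, and on acidification the (R)-2'-hydroxyl closes the δ-lactone without any bond to a stereocentre being broken.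

## Compound list

1 | nona-1,8-diene | C=CCCCCCC=C | starting material
2 | 1,2:8,9-diepoxynonane (isomer mixture) | C1OC1CCCCCC1CO1 | intermediate
3 | (2R,8R)-1,2:8,9-diepoxynonane | C1O[C@@H]1CCCCC[C@@H]1CO1 | intermediate
4 | n-butylmagnesium bromide | CCCC[Mg]Br | starting material
5 | (6S,12R)-12,13-epoxytridecan-6-ol | CCCCC[C@H](O)CCCCC[C@@H]1CO1 | intermediate
6 | carbon monoxide | [C-]#[O+] | starting material
7 | (4R)-4-[(6S)-6-hydroxyundecyl]oxetan-2-one | CCCCC[C@H](O)CCCCC[C@@H]1CC(=O)O1 | intermediate
8 | 4-hydroxy-6-methyl-2H-pyran-2-one | CC1=CC(O)=CC(=O)O1 | starting material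
9 | 6-[(4R,10S)-4,10-dihydroxy-2-oxopentadecyl]-4-hydroxy-2H-pyran-2-one | CCCCC[C@H](O)CCCCC[C@@H](O)CC(=O)CC1=CC(O)=CC(=O)O1 | intermediate
10 | (9R,15S)-9,15-dihydroxy-3,5,7-trioxoicosanoic acid | CCCCC[C@H](O)CCCCC[C@@H](O)CC(=O)CC(=O)CC(=O)CC(=O)O | intermediate
11 | 2,4-dihydroxy-6-[(2R,8S)-2,8-dihydroxytridecyl]benzoic acid | CCCCC[C@H](O)CCCCC[C@@H](O)Cc1cc(O)cc(O)c1C(=O)O | intermediate
12 | (3R)-6,8-dihydroxy-3-[(6S)-6-hydroxyundecyl]-3,4-dihydro-1H-isochromen-1-one (CNP0198395.1) | CCCCC[C@H](O)CCCCC[C@@H]1Cc2cc(O)cc(O)c2C(=O)O1 | target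

## Summary

Total step count: 5. Longest linear sequence: 5 (1 → 2 → 3 → 5 → 7 → 12).

Steps most likely to fail:

Step 5 (cascade). The risks are enolisation or alkyl-side opening of 7 instead of acyl attack, retro-aldol or dehydration of the β-hydroxy ketone in base before the aldol closes, and decarboxylation of 11 if the acid stage is heated. The fallback sets out from 7 and returns at 12 by a stepwise, protected dioxinone variant of the same polyketide logic. Compound 7 is opened with MeNH(OMe)·HCl and Me2AlCl (CH2Cl2, 0 °C) to the Weinreb amide (3R,9S)-3,9-dihydroxy-N-methoxy-N-methyltetradecanamide F1. Both hydroxyls are silylated (Et3SiCl, imidazole, DMF) to give (3R,9S)-N-methoxy-N-methyl-3,9-bis(triethylsilyloxy)tetradecanamide F2. Separately, the lithium dienolate of commercial 2,2,6-trimethyl-4H-1,3-dioxin-4-one (LiN(SiMe3)2, THF, −78 °C) is C-acylated with acetyl chloride to give 2,2-dimethyl-6-(2-oxopropyl)-4H-1,3-dioxin-4-one F3. The dianion of F3 (LiN(iPr)2, 2 equiv) is acylated with F2 to give 6-[(6R,12S)-2,4-dioxo-6,12-bis(triethylsilyloxy)heptadecyl]-2,2-dimethyl-4H-1,3-dioxin-4-one F4. Et3N in CH2Cl2 aromatises F4 to 7-hydroxy-2,2-dimethyl-5-[(2R,8S)-2,8-bis(triethylsilyloxy)tridecyl]-4H-1,3-benzodioxin-4-one F5. Aqueous HF in MeCN then removes both silyl groups, and the freed (R)-2'-hydroxyl opens the benzodioxinone with loss of acetone to give 12.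

Step 4 (carbonylation with a free hydroxyl). The risks are hydroxyl binding to the aluminium cation, epoxide-to-ketone isomerisation and oligomerisation. The fallback sets out from 5 and returns at 7 by ring-opening alkoxycarbonylation instead of ring expansion. Co2(CO)8 (5 mol %) with 3-hydroxypyridine (10 mol %) under CO (40 bar) in MeOH–THF at 60 °C converts 5 to methyl (3R,9S)-3,9-dihydroxytetradecanoate F6, with CO again entering at the CH2 terminus and retention at the stereocentre. LiOH in THF–H2O gives (3R,9S)-3,9-dihydroxytetradecanoic acid F7. Carboxyl-activating β-lactonisation (PhSO2Cl, pyridine, 0 °C), in which the 3-hydroxyl attacks the mixed anhydride so that C3 keeps its configuration, then returns 7.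

Step 3 (statistical mono-opening of a precious bis-epoxide). The risks are bis-addition, a low ceiling on yield, and bromohydrin formation. The fallback sets out from 4 and returns at 5 by a non-statistical chiral-pool build-up that makes steps 1 and 2 unnecessary. Compound 4 is added to (S)-epichlorohydrin (CuI cat., THF, −40 °C) to give (2S)-1-chloroheptan-2-ol F8. NaOH closes F8 to (2S)-2-pentyloxirane F9. F9 is opened with hex-5-enylmagnesium bromide (bought as a THF solution) and CuI to give (8S)-tridec-1-en-8-ol F10. Epoxidation with mCPBA gives (6S)-12,13-epoxytridecan-6-ol F11 as a 1:1 mixture at C12. Resolution of C12 with (R,R)-(salen)Co(OAc) and H2O (0.55 equiv) hydrolyses the (12S)-epimer and leaves 5.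

## Further compounds

F1 | step 5 | (3R,9S)-3,9-dihydroxy-N-methoxy-N-methyltetradecanamide | CCCCC[C@H](O)CCCCC[C@@H](O)CC(=O)N(C)OC
F2 | step 5 | (3R,9S)-N-methoxy-N-methyl-3,9-bis(triethylsilyloxy)tetradecanamide | CCCCC[C@H](O[Si](CC)(CC)CC)CCCCC[C@@H](O[Si](CC)(CC)CC)CC(=O)N(C)OC
F3 | step 5 | 2,2-dimethyl-6-(2-oxopropyl)-4H-1,3-dioxin-4-one | CC(=O)CC1=CC(=O)OC(C)(C)O1
F4 | step 5 | 6-[(6R,12S)-2,4-dioxo-6,12-bis(triethylsilyloxy)heptadecyl]-2,2-dimethyl-4H-1,3-dioxin-4-one | CCCCC[C@H](O[Si](CC)(CC)CC)CCCCC[C@@H](O[Si](CC)(CC)CC)CC(=O)CC(=O)CC1=CC(=O)OC(C)(C)O1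
F5 | step 5 | 7-hydroxy-2,2-dimethyl-5-[(2R,8S)-2,8-bis(triethylsilyloxy)tridecyl]-4H-1,3-benzodioxin-4-one | CCCCC[C@H](O[Si](CC)(CC)CC)CCCCC[C@@H](O[Si](CC)(CC)CC)Cc1cc(O)cc2OC(C)(C)OC(=O)c12
F6 | step 4 | methyl (3R,9S)-3,9-dihydroxytetradecanoate | CCCCC[C@H](O)CCCCC[C@@H](O)CC(=O)OC
F7 | step 4 | (3R,9S)-3,9-dihydroxytetradecanoic acid | CCCCC[C@H](O)CCCCC[C@@H](O)CC(=O)O
F8 | step 3 | (2S)-1-chloroheptan-2-ol | ClC[C@@H](O)CCCCC
F9 | step 3 | (2S)-2-pentyloxirane | CCCCC[C@H]1CO1
F10 | step 3 | (8S)-tridec-1-en-8-ol | CCCCC[C@H](O)CCCCCC=C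
F11 | step 3 | (6S)-12,13-epoxytridecan-6-ol (1:1 mixture of C12 epimers) | CCCCC[C@H](O)CCCCCC1CO1
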